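**Retrosynthetic overview**
- The target is cut at the aryl C6–C1' bond into 6-bromo-7-methoxycoumarin and an (R)-α-isovaleryloxy aldehyde. A light-driven Ni/Cr carbonyl arylation joins them and sets C1', with the ester already on the correct oxygen.
- The aldehyde comes from glycol cleavage (loss of acetone) of the mono-isovalerate of a C2-symmetric tetraol.
- The tetraol comes from dimethyl D-tartrate and MeMgBr. One tartrate carbinol becomes C2' unchanged; the other becomes C1', whose configuration is erased and reset.
- The bromocoumarin comes from 5-bromo-2-hydroxy-4-methoxybenzaldehyde by Wittig olefination and lactonisation.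
- Ring order: the benzene ring is bought; the pyranone ring is closed before the fragment union; no other ring is made.

Assumption: the SMILES is read as the (1S,2S) erythro (anti) diol mono-ester with the ester on the carbinol next to the CMe2OH group; reagents named without a number are bought.

**Step 1**
Reactants: 1 dimethyl D-tartrate, dimethyl (2S,3S)-2,3-dihydroxybutanedioate
Product: 2 (3S,4S)-2,5-dimethylhexane-2,3,4,5-tetraol
Conditions: MeMgBr (7 equiv), THF/Et2O, 0 °C to reflux; sat. aq NH4Cl; continuous EtOAc extraction
Reagents that add atoms: methylmagnesium bromide, C[Mg]Br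
Why: Exhaustive Grignard addition converts both esters into CMe2OH groups while the two stereocentres sit as magnesium alkoxides, are not enolised and keep their (S,S) configuration.

**Step 2**
Reactants: 2 (3S,4S)-2,5-dimethylhexane-2,3,4,5-tetraol
Product: 3 (3S,4S)-2,4,5-trihydroxy-2,5-dimethylhexan-3-yl 3-methylbutanoate
Conditions: i-BuCOCl (0.95 equiv), Me2SnCl2 (5 mol %), K2CO3 (2 equiv), THF, 0 °C to rt
Reagents that add atoms: 3-methylbutanoyl chloride (isovaleryl chloride), CC(C)CC(=O)Cl
Why: Tin-catalysed mono-acylation of a 1,2-diol through its stannylene acetal acylates one secondary oxygen; the two secondary hydroxyls are homotopic, so only one mono-ester exists, and the tertiary hydroxyls do not react.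

**Step 3**
Reactants: 3 (3S,4S)-2,4,5-trihydroxy-2,5-dimethylhexan-3-yl 3-methylbutanoate
Product: 4 (2R)-3-hydroxy-3-methyl-1-oxobutan-2-yl 3-methylbutanoate
Conditions: NaIO4 on silica gel (1.5 equiv), CH2Cl2, 0 °C to rt; filter, concentrate cold, use at once
Reagents that add atoms: none
Why: Malaprade glycol cleavage cuts the only free vicinal diol (secondary/tertiary) to the aldehyde and acetone without touching the ester-bearing stereocentre, whose label changes from S to R only because CHO now outranks CMe2OH.

**Step 4**
Reactants: 5 5-bromo-2-hydroxy-4-methoxybenzaldehyde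
Product: 8 6-bromo-7-methoxy-2H-chromen-2-one, via E-cinnamate ester 6 (not isolated), via Z-cinnamate ester 7 (not isolated)
Conditions: Ph3P=CHCO2Et (1.2 equiv), N,N-diethylaniline, reflux (about 215 °C), 4 h
Reagents that add atoms: ethyl (triphenylphosphoranylidene)acetate, CCOC(=O)C=P(c1ccccc1)(c1ccccc1)c1ccccc1
Why: Wittig olefination gives the E-cinnamate, which at this temperature isomerises to the Z-ester and lactonises with loss of ethanol (the Wittig/thermal lactonisation route to coumarins), leaving the aryl bromide and methyl ether intact.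

**Step 5**
Reactants: 8 6-bromo-7-methoxy-2H-chromen-2-one; 4 (2R)-3-hydroxy-3-methyl-1-oxobutan-2-yl 3-methylbutanoate
Product: 9 (1S,2S)-1,3-dihydroxy-1-(7-methoxy-2-oxo-2H-chromen-6-yl)-3-methylbutan-2-yl 3-methylbutanoate
Conditions: 4 (1.3 equiv), Ru(bpy)3(PF6)2 (1 mol %), CrCl2 (15 mol %), NiBr2(dme) (3 mol %), neocuproine (3.5 mol %), Hantzsch ester (1.5 equiv), 2,6-lutidine (1.5 equiv), MeCN/THF 3:1, 455 nm LEDs, 15 °C, argon
Reagents that add atoms: none
Why: Proposed new method: a visible-light-driven Ni/Cr Nozaki–Hiyama–Kishi (NHK) arylation with the Hantzsch ester as the only stoichiometric reductant. Photoexcited Ru(bpy)3(PF6)2 is quenched by the Hantzsch ester, and the reduced photocatalyst (about −1.3 V vs SCE) returns trivalent chromium to divalent chromium, which reduces the nickel–neocuproine complex to zerovalent nickel. Nickel inserts into the C–Br bond of 8 and passes the aryl group to chromium, and the aryl–chromium species adds to the aldehyde of 4 in the Cornforth/polar Felkin–Anh sense (C2–O bond anti to C=O, attack past the small H and away from the CMe2OH group; a six-membered chromium chelate through the tertiary hydroxyl exposes the same face). This gives the anti (erythro) carbinol, (1S) beside the bought centre, which is (2S) in 9 by ranking only. The chromium alkoxide is released by the lutidinium acid made in the cycle, so the neighbouring ester never meets a basic alkoxide and does not migrate. The low triplet energy of the ruthenium sensitiser and 455 nm light avoid coumarin [2+2] dimerisation. The closest known reaction types are Mn- or cathode-driven catalytic NHK arylation and photoredox/chromium allylation of aldehydes.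

**Compound list**
1 | dimethyl D-tartrate, dimethyl (2S,3S)-2,3-dihydroxybutanedioate | COC(=O)[C@@H](O)[C@H](O)C(=O)OC | starting material
2 | (3S,4S)-2,5-dimethylhexane-2,3,4,5-tetraol | CC(C)(O)[C@@H](O)[C@H](O)C(C)(C)O | intermediate
3 | (3S,4S)-2,4,5-trihydroxy-2,5-dimethylhexan-3-yl 3-methylbutanoate | CC(C)(O)[C@@H](O)[C@H](OC(=O)CC(C)C)C(C)(C)O | intermediate
4 | (2R)-3-hydroxy-3-methyl-1-oxobutan-2-yl 3-methylbutanoate | O=C[C@H](OC(=O)CC(C)C)C(C)(C)O | intermediate
5 | 5-bromo-2-hydroxy-4-methoxybenzaldehyde | COc1cc(O)c(C=O)cc1Br | starting material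
6 | ethyl (2E)-3-(5-bromo-2-hydroxy-4-methoxyphenyl)prop-2-enoate | CCOC(=O)/C=C/c1cc(Br)c(OC)cc1O | intermediate
7 | ethyl (2Z)-3-(5-bromo-2-hydroxy-4-methoxyphenyl)prop-2-enoate | CCOC(=O)/C=C\c1cc(Br)c(OC)cc1O | intermediate
8 | 6-bromo-7-methoxy-2H-chromen-2-one (6-bromo-7-methoxycoumarin) | COc1cc2oc(=O)ccc2cc1Br | intermediate
9 | (1S,2S)-1,3-dihydroxy-1-(7-methoxy-2-oxo-2H-chromen-6-yl)-3-methylbutan-2-yl 3-methylbutanoate | COc1cc2oc(=O)ccc2cc1[C@H](O)[C@H](OC(=O)CC(C)C)C(C)(C)O | target

**Step count and risks**
Total steps: 5. Longest linear sequence: 4 steps (1 → 2 → 3 → 4 → 9); step 4 is a one-step side branch.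

Step 5 (the proposed new reaction) is the most likely to fail. The risks are protodebromination of 8, pinacol coupling, dehydration or epimerisation of the labile aldehyde 4, and a modest erythro/threo ratio (the minor threo isomer would be removed by chromatography). The fallback uses known chemistry and leaves the light-driven catalytic cycle for a stoichiometric thermal organochromium addition with a more reactive halide. It sets out from 8: copper-catalysed halogen exchange (CuI 5 mol %, N,N'-dimethylethylenediamine 10 mol %, NaI 2 equiv, dioxane, 110 °C) gives 6-iodo-7-methoxy-2H-chromen-2-one F1. F1 is then coupled with 4 in the classical NHK reaction (CrCl2 4 equiv, NiCl2 2 mol %, degassed DMSO, rt), with the same Cornforth control, and comes back to the route at 9.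

Step 2 may over-acylate to the 3,4-diester or show poor mono-selectivity. The fallback tells the two carbinols apart before the Grignard addition and sets out from 1. Bu2SnO (toluene, reflux) then BnBr and CsF (DMF) give dimethyl (2S,3S)-2-(benzyloxy)-3-hydroxybutanedioate F2. MeMgBr (6 equiv, THF) gives (3S,4S)-4-(benzyloxy)-2,5-dimethylhexane-2,3,5-triol F3. Acylation of its only secondary hydroxyl (isovaleryl chloride, pyridine, DMAP cat., CH2Cl2, 0 °C) gives (3S,4S)-4-(benzyloxy)-2,5-dihydroxy-2,5-dimethylhexan-3-yl 3-methylbutanoate F4. Hydrogenolysis (H2, Pd/C, EtOAc) comes back to the route at 3.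

Step 1 may stall because the unprotected hydroxy diester forms insoluble magnesium alkoxides, and the tetraol is very water-soluble and hard to isolate. The fallback protects the diol first and sets out from 1. 2,2-Dimethoxypropane with TsOH (cat.) gives dimethyl (4S,5S)-2,2-dimethyl-1,3-dioxolane-4,5-dicarboxylate F5. MeMgBr (5 equiv, THF) gives the ether-soluble 2,2'-[(4S,5S)-2,2-dimethyl-1,3-dioxolane-4,5-diyl]di(propan-2-ol) F6. Acidic resin (Dowex 50W, H+ form, MeOH/H2O, 50 °C) removes the acetonide and comes back to the route at 2.

**Further compounds**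
F1 | step 5 | 6-iodo-7-methoxy-2H-chromen-2-one | COc1cc2oc(=O)ccc2cc1I
F2 | step 2 | dimethyl (2S,3S)-2-(benzyloxy)-3-hydroxybutanedioate | COC(=O)[C@@H](O)[C@H](OCc1ccccc1)C(=O)OC
F3 | step 2 | (3S,4S)-4-(benzyloxy)-2,5-dimethylhexane-2,3,5-triol | CC(C)(O)[C@@H](O)[C@H](OCc1ccccc1)C(C)(C)O
F4 | step 2 | (3S,4S)-4-(benzyloxy)-2,5-dihydroxy-2,5-dimethylhexan-3-yl 3-methylbutanoate | CC(C)(O)[C@@H](OC(=O)CC(C)C)[C@H](OCc1ccccc1)C(C)(C)O
F5 | step 1 | dimethyl (4S,5S)-2,2-dimethyl-1,3-dioxolane-4,5-dicarboxylate | COC(=O)[C@H]1OC(C)(C)O[C@@H]1C(=O)OC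
F6 | step 1 | 2,2'-[(4S,5S)-2,2-dimethyl-1,3-dioxolane-4,5-diyl]di(propan-2-ol) | CC(C)(O)[C@H]1OC(C)(C)O[C@@H]1C(C)(C)O
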